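## Analysis of the target

Compound 12 is a flavanone: a chroman-4-one in which the benzo ring (ring A) is fused to a dihydropyranone (ring C), with a 3,4-dimethoxyphenyl group (ring B) on C2. Ring A carries no hydrogen: C5, C6 and C7 bear methoxy groups, C8 a free hydroxyl, C8a the ring oxygen O1 and C4a the C4 carbonyl. Five oxygens therefore sit side by side, and exactly one of them must end up unmethylated. The only stereocentre is C2 (S), which is benzylic to ring B, alpha to O1 and beta to the C4 ketone. It is fragile: base opens ring C through the C3 enolate to the 2'-hydroxychalcone (retro-oxa-Michael), and acid can ionise the C2–O1 bond with help from the para-methoxy group of ring B; both paths racemise C2. The free C8 phenol on an electron-rich ring is also easily oxidised. The synthesis is hard for two reasons: one labile stereocentre has to be set and then handled gently, and the C8 and C8a oxygens have to be told apart from each other and from three methoxy groups on a crowded ring. The strategy rests on the C2–H bond: in a ring-open precursor C2 is the CH2 of an aryl benzyl ether, its hydrogens are made hydridic by O1 and by ring B, and it lies within reach of C3, the carbon next to the C4 carbonyl on ring A.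

## Retrosynthetic reasoning

**12 to 11 (O–Si at C8).** The last operation should be one that neither acid nor base can spoil. Cutting the silicon–oxygen bond at C8 leads to silyl ether 11. Its cleavage needs only buffered fluoride, which touches neither the C3 enolate position nor the C2–O1 bond nor the five methyl ethers.

**11 to 10 (C2–C3).** Ring C could be opened at O1–C2, but the forward oxa-Michael closure of a chalcone is reversible and hard to steer enantioselectively. Cutting C2–C3 instead places every atom of rings A and B in a simple aryl benzyl ether. The forward reaction is the insertion of a metal carbenoid at C3 into the C2–H bond of diazoketone 10. It is irreversible, neutral, closes ring C and creates C2 in the same event, and lands directly at the ketone oxidation level. It has to choose one of two enantiotopic hydrogens and has to beat attack of the carbenoid on the O1 lone pair.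

**10 to 8 (the diazo group on C3, via 9).** The diazo carbon is the methyl carbon of an aryl methyl ketone. Activation as trifluoroacetyl diketone 9 lets a sulfonyl azide transfer the diazo group while the activating acyl group leaves. The acetyl group is what a Friedel–Crafts acylation puts on ring A, so no carboxylic acid or diazomethane is needed.

**8 to 7 (O–Si at C8).** The C8 hydroxyl must be masked before the amide base and the carbenoid: a free phenol would consume base and invite O–H insertion. A triisopropylsilyl ether is bulky enough to survive both and leaves cleanly at the end.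

**7 to 5 (C8–O, via 6).** The C8 oxygen is traced back to a formyl carbon. A peracid inserts oxygen between ring A and the formyl group (aryl migration), giving formate 6, and mild solvolysis frees phenol 7. A carbon substituent is easier to bring to the last free ring position than an oxygen.

**5 to 3 and 4 (O1–CH2).** The ether bond is cut to phenol 3 and benzylic chloride 4. At this stage O1 is the only hydroxyl on ring A, so the alkylation needs no regiocontrol and no free catechol is ever handled. Chloride 4 brings in C2 and all of ring B.

**3 to 2 (C8–CHO).** The formyl group enters at the single unsubstituted carbon of ring A, which is ortho to the phenol and para to a methoxy group.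

**2 to 1 (C4a–C4).** The acetyl group comes from ortho-acylation of symmetric phenol 1; both open positions are equivalent, so only one product can form.

## Alternatives that were turned down

**Alternative 1: ring A built by ring expansion of a squarate-derived cyclobutenone.** The disconnection removes the C4a–C5 bond and with it the aromatic ring. C5 to C8 come from a squaric ester, and C4a/C8a are the enol-ether double bond of a preformed, enantiopure dihydropyran. In the forward direction 4-[(2S,4S)-4-(tert-butyldimethylsilyloxy)-2-(3,4-dimethoxyphenyl)-3,4-dihydro-2H-pyran-6-yl]-2,3-dimethoxy-4-(trimethylsilyloxy)cyclobut-2-en-1-one A1 is heated. Four-electron ring opening gives a dienylketene, six-electron closure onto C4a follows, and tautomerisation with silyl transfer gives (2S,4S)-4-(tert-butyldimethylsilyloxy)-2-(3,4-dimethoxyphenyl)-6,7-dimethoxy-8-(trimethylsilyloxy)chroman-5-ol A2.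
- For it: the substitution pattern of ring A is dictated by connectivity, the C8 oxygen emerges already differentiated (silyl ether) from C5 (free hydroxyl), the step is thermal and neutral, and C2 is not involved in the ring-forming event.
- Against it: C2 must be set earlier by a separate asymmetric step, together with a C4 stereocentre that is later destroyed. A1 requires metalation of the enol-ether carbon of a dihydropyran that also offers a benzylic C2–H and a dimethoxyarene open to ortho-metalation. A2 still needs O-methylation at C5, unmasking and oxidation of C4 and removal of the C8 silyl group. At the temperature of the rearrangement, loss of silanol across C3–C4 to a chromene is a plausible leak.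
- Comparison: on the construction of ring A this route is cleaner than the formylation/oxidation sequence used here, and that point is conceded. The chosen route buys ring A with four of its oxygens in place, makes C2 in the ring-closing step and arrives at the C4 ketone without redox adjustment, in clearly fewer steps.

**Alternative 2: ring B built on a C2 alkyne.** The disconnection cuts C1'–C2' and C5'–C6' of ring B. Forward, (2S)-8-(benzyloxy)-2-ethynyl-5,6,7-trimethoxychroman-4-one A3 and 2,3-dimethoxybuta-1,3-diene A4 combine in a cobalt-catalysed [4+2] reaction (CoBr2(dppe), Zn, ZnI2) to (2S)-8-(benzyloxy)-2-(4,5-dimethoxycyclohexa-1,4-dien-1-yl)-5,6,7-trimethoxychroman-4-one A5. Dehydrogenation to the arene and debenzylation would follow.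
- For it: while C2 is being set it is propargylic rather than a doubly activated benzylic ether, so it is less prone to ionisation. The diene A4 is symmetric, so the cycloaddition has no regiochemical question. Conjugate alkynylation of chromones is an established way to make such a centre, arguably more predictable than the enantioselectivity of a C–H insertion.
- Against it: ring B is a commodity aryl group and is here made in two steps. A3 must first be prepared in enantiopure form from an electron-rich, poorly electrophilic chromone. A5 is a bis-enol ether that hydrolyses easily, and it must be aromatised by an oxidant that spares the benzylic C2–H of the product and the electron-rich ring A. The Lewis-acidic zinc salt meets a beta-alkoxy ketone that can open by retro-Michael reaction. The final hydrogenolysis has to spare the benzylic C2–O1 bond.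
- Comparison: the alternative is stronger on precedent for the stereocentre. The chosen route introduces ring B intact from 4 and needs no oxidation-level changes on it.

**Alternative 3: ortho-quinone methide hetero-Diels–Alder reaction.** The disconnection cuts C3–C4 and O1–C2. Forward, 3-(benzyloxy)-2-hydroxy-4,5,6-trimethoxybenzaldehyde A6 is converted under a chiral BINOL-derived phosphoric acid into a 4-methoxy ortho-quinone methide, which adds 3,4-dimethoxystyrene A7 to give (2S,4S)-8-(benzyloxy)-2-(3,4-dimethoxyphenyl)-4,5,6,7-tetramethoxychromane A8.
- For it: it is the most convergent plan. Two bonds, ring C and C2 arise in one intermolecular step, the polarity of the partners fixes the regiochemistry, no diazo compound is handled and no oxonium ylide can interfere. On convergence and safety it is stronger than the chosen route.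
- Against it: A8 has C4 at the wrong oxidation level, as a methyl ether. That ether must be singled out among six methoxy groups, hydrolysed and oxidised, under acid that can also ionise the C2–O1 bond next to the para-methoxyphenyl ring. A7 has no hydrogen-bonding handle for the phosphoric acid, so the organisation needed for face selection is weak. A6 needs the same work on the pentaoxygenated arene as the chosen route, so nothing is saved there.
- Comparison: the chosen route is intramolecular, delivers the ketone directly, and asks the catalyst only to distinguish two hydrogens on one carbon.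

Key step: step 7

Assumption: one enantiomer of Rh2(PTTL)4 is taken to insert into the pro-S hydrogen of the OCH2 group (giving 2S); which enantiomer does so is to be established on the first run.

## Route

Step 1
Reactants: 1 3,4,5-trimethoxyphenol
Product: 2 1-(6-hydroxy-2,3,4-trimethoxyphenyl)ethan-1-one
Conditions: AcOH, BF3·OEt2, 90 °C; then aq NaOAc
Reagents that add atoms: acetic acid, CC(=O)O
Why: Friedel–Crafts (Fries-type) ortho-acylation of an electron-rich phenol; the two open positions are equivalent, and the product is held as a boron chelate that resists a second acylation until it is hydrolysed on work-up.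

Step 2
Reactants: 2 1-(6-hydroxy-2,3,4-trimethoxyphenyl)ethan-1-one
Product: 3 3-acetyl-2-hydroxy-4,5,6-trimethoxybenzaldehyde
Conditions: (CH2)6N4, CF3CO2H, 85 °C; then aq HCl, 60 °C
Reagents that add atoms: hexamethylenetetramine, C1N2CN3CN1CN(C2)C3; water, O
Why: Duff formylation; the iminium electrophile has only one ring position to attack (ortho to the phenol, para to a methoxy group), and the acidic medium leaves the methyl ketone alone, where a chloroiminium (Vilsmeier) reagent would attack it.

Step 3
Reactants: 3 3-acetyl-2-hydroxy-4,5,6-trimethoxybenzaldehyde; 4 3,4-dimethoxybenzyl chloride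
Product: 5 3-acetyl-2-[(3,4-dimethoxybenzyl)oxy]-4,5,6-trimethoxybenzaldehyde
Conditions: K2CO3, NaI (cat.), DMF, 60 °C
Reagents that add atoms: none
Why: Williamson ether synthesis; the acidic, doubly chelated phenol is the only hydroxyl present, so the reactive benzylic halide can only end up on O1, and the fully substituted ring rules out C-alkylation.

Step 4
Reactants: 5 3-acetyl-2-[(3,4-dimethoxybenzyl)oxy]-4,5,6-trimethoxybenzaldehyde
Product: 7 1-{2-[(3,4-dimethoxybenzyl)oxy]-3-hydroxy-4,5,6-trimethoxyphenyl}ethan-1-one, via aryl formate 6 (not isolated)
Conditions: mCPBA, CH2Cl2, 0 °C to rt; then Et3N, MeOH, rt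
Reagents that add atoms: 3-chloroperoxybenzoic acid, O=C(OO)c1cccc(Cl)c1
Why: Baeyer–Villiger (Dakin-type) oxidation; the aryl group, with alkoxy groups ortho and para to the formyl carbon, migrates readily to give formate 6, the hindered aryl methyl ketone reacts far more slowly, and methanolysis of the formate releases the phenol.

Step 5
Reactants: 7 1-{2-[(3,4-dimethoxybenzyl)oxy]-3-hydroxy-4,5,6-trimethoxyphenyl}ethan-1-one
Product: 8 1-{2-[(3,4-dimethoxybenzyl)oxy]-4,5,6-trimethoxy-3-[(triisopropylsilyl)oxy]phenyl}ethan-1-one
Conditions: TIPSCl, imidazole, DMF, 40 °C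
Reagents that add atoms: chlorotriisopropylsilane, CC(C)[Si](Cl)(C(C)C)C(C)C
Why: Imidazole-promoted silylation of the only free hydroxyl; the bulky aryl silyl ether should withstand the amide base, the aqueous amine and the carbenoid of the next two steps and still yield to fluoride at the end.

Step 6
Reactants: 8 1-{2-[(3,4-dimethoxybenzyl)oxy]-4,5,6-trimethoxy-3-[(triisopropylsilyl)oxy]phenyl}ethan-1-one
Product: 10 2-diazo-1-{2-[(3,4-dimethoxybenzyl)oxy]-4,5,6-trimethoxy-3-[(triisopropylsilyl)oxy]phenyl}ethan-1-one, via trifluoroacetyl diketone 9 (not isolated)
Conditions: LiHMDS, THF, −78 °C; CF3CO2CH2CF3, −78 °C; cold 5% aq HCl; then MsN3, Et3N, H2O (1 equiv), MeCN, rt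
Reagents that add atoms: methanesulfonyl azide, CS(=O)(=O)N=[N+]=[N-] (the two diazo nitrogens of 10); 2,2,2-trifluoroethyl trifluoroacetate, O=C(OCC(F)(F)F)C(F)(F)F (the trifluoroacetyl group of 9 only)
Why: Claisen-type C-acylation of the lithium enolate gives diketone 9, whose acidic methylene accepts the diazo group from the sulfonyl azide (Regitz-type deacylative diazo transfer) with loss of the trifluoroacetyl group as the N-acyl sulfonamide; the silyl ether and the benzyl ether are inert under these conditions.

Step 7
Reactants: 10 2-diazo-1-{2-[(3,4-dimethoxybenzyl)oxy]-4,5,6-trimethoxy-3-[(triisopropylsilyl)oxy]phenyl}ethan-1-one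
Product: 11 (2S)-2-(3,4-dimethoxyphenyl)-5,6,7-trimethoxy-8-[(triisopropylsilyl)oxy]-2,3-dihydro-4H-chromen-4-one
Conditions: Rh2(PTTL)4 (dirhodium tetrakis[N-phthaloyl-tert-leucinate], 2 mol %, the enantiomer that gives the 2S product), toluene, −20 °C to 0 °C, slow addition of 10
Reagents that add atoms: none
Why: The divalent rhodium dimer adds to the diazo carbon, N2 leaves and an electrophilic carbenoid stands at C3; it engages the C2–H bond in a three-centre transition state with hydride-transfer character, the charge building at C2 being carried by O1 and the dimethoxyphenyl ring, and the C2–C3 bond forms as the catalyst is released. The closest known reaction type is the dirhodium-carboxylate-catalysed intramolecular C–H insertion of 2-alkoxyaryl diazo ketones to chroman-4-ones, which has also been run with chiral carboxylates. Ring C closes as a six-membered ring by 1,6-insertion; the usual five-membered mode has no C–H bond to use, because the atom in that position is O1 itself. C2 is the only new stereocentre and is set by the catalyst alone: the pocket of phthalimido tert-leucinate ligands has to distinguish the two enantiotopic hydrogens, and insertion into the pro-S hydrogen with retention gives 2S. Three selectivities are needed. Attack on the O1 lone pair (oxonium ylide, then Stevens 1,2-shift of the benzyl group to a 2-benzylbenzofuran-3-one) should be held back by using a rhodium carboxylate rather than a copper catalyst, by O1 being an aryl ether shielded by the neighbouring silyloxy group, and by the low temperature. Insertion into the methyl C–H bonds of the C5 methoxy group, which lie at the same distance on the other side of the carbonyl, should lose to the far more hydridic secondary, alpha-oxygen, electron-rich benzylic C–H bond. Slow addition at high dilution keeps carbene dimerisation down.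

Step 8
Reactants: 11 (2S)-2-(3,4-dimethoxyphenyl)-5,6,7-trimethoxy-8-[(triisopropylsilyl)oxy]-2,3-dihydro-4H-chromen-4-one
Product: 12 (2S)-2-(3,4-dimethoxyphenyl)-8-hydroxy-5,6,7-trimethoxy-2,3-dihydro-4H-chromen-4-one
Conditions: HF·pyridine, pyridine, THF, 0 °C to rt
Reagents that add atoms: none
Why: Fluoride-induced cleavage of the aryl silyl ether, driven by the strength of the Si–F bond; the buffered, weakly acidic medium generates neither a phenoxide nor a C3 enolate, so ring C should not open and C2 should keep its configuration, and the methyl ethers are untouched.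

## Compound list

1 | 3,4,5-trimethoxyphenol | COc1cc(O)cc(OC)c1OC | starting material
2 | 1-(6-hydroxy-2,3,4-trimethoxyphenyl)ethan-1-one | CC(=O)c1c(O)cc(OC)c(OC)c1OC | intermediate
3 | 3-acetyl-2-hydroxy-4,5,6-trimethoxybenzaldehyde | CC(=O)c1c(O)c(C=O)c(OC)c(OC)c1OC | intermediate
4 | 3,4-dimethoxybenzyl chloride | COc1ccc(CCl)cc1OC | starting material
5 | 3-acetyl-2-[(3,4-dimethoxybenzyl)oxy]-4,5,6-trimethoxybenzaldehyde | COc1ccc(COc2c(C(C)=O)c(OC)c(OC)c(OC)c2C=O)cc1OC | intermediate
6 | 3-acetyl-2-[(3,4-dimethoxybenzyl)oxy]-4,5,6-trimethoxyphenyl formate | COc1ccc(COc2c(C(C)=O)c(OC)c(OC)c(OC)c2OC=O)cc1OC | intermediate (not isolated)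
7 | 1-{2-[(3,4-dimethoxybenzyl)oxy]-3-hydroxy-4,5,6-trimethoxyphenyl}ethan-1-one | COc1ccc(COc2c(C(C)=O)c(OC)c(OC)c(OC)c2O)cc1OC | intermediate
8 | 1-{2-[(3,4-dimethoxybenzyl)oxy]-4,5,6-trimethoxy-3-[(triisopropylsilyl)oxy]phenyl}ethan-1-one | COc1ccc(COc2c(C(C)=O)c(OC)c(OC)c(OC)c2O[Si](C(C)C)(C(C)C)C(C)C)cc1OC | intermediate
9 | 1-{2-[(3,4-dimethoxybenzyl)oxy]-4,5,6-trimethoxy-3-[(triisopropylsilyl)oxy]phenyl}-4,4,4-trifluorobutane-1,3-dione | COc1ccc(COc2c(C(=O)CC(=O)C(F)(F)F)c(OC)c(OC)c(OC)c2O[Si](C(C)C)(C(C)C)C(C)C)cc1OC | intermediate (not isolated)
10 | 2-diazo-1-{2-[(3,4-dimethoxybenzyl)oxy]-4,5,6-trimethoxy-3-[(triisopropylsilyl)oxy]phenyl}ethan-1-one | COc1ccc(COc2c(C(=O)C=[N+]=[N-])c(OC)c(OC)c(OC)c2O[Si](C(C)C)(C(C)C)C(C)C)cc1OC | intermediate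
11 | (2S)-2-(3,4-dimethoxyphenyl)-5,6,7-trimethoxy-8-[(triisopropylsilyl)oxy]-2,3-dihydro-4H-chromen-4-one | COc1ccc([C@@H]2CC(=O)c3c(c(O[Si](C(C)C)(C(C)C)C(C)C)c(OC)c(OC)c3OC)O2)cc1OC | intermediate
12 | (2S)-2-(3,4-dimethoxyphenyl)-8-hydroxy-5,6,7-trimethoxy-2,3-dihydro-4H-chromen-4-one | COc1ccc([C@@H]2CC(=O)c3c(c(O)c(OC)c(OC)c3OC)O2)cc1OC | target

## Step count and risk

Total steps: 8. Longest linear sequence: 8 steps (1 to 12); 4 enters at step 3.

**Step 7 (key step).** The most likely failure is capture of the carbenoid by the O1 lone pair followed by 1,2-migration of the electron-rich benzyl group, which would give a benzofuranone instead of ring C. The second is poor discrimination between the two enantiotopic hydrogens: insertion into so hydridic a C–H bond is early and asynchronous, close to hydride transfer followed by ion-pair collapse, and this loosens the catalyst's grip. The fallback sets out from 8 and returns at 11; it forms the C2–C1' bond instead of C2–C3. Hydrogenolysis of the benzyl-type ether of 8 (H2, Pd/C, EtOAc) should give 1-{2-hydroxy-4,5,6-trimethoxy-3-[(triisopropylsilyl)oxy]phenyl}ethan-1-one F1. Condensation with N,N-dimethylformamide dimethyl acetal should give (E)-3-(dimethylamino)-1-{2-hydroxy-4,5,6-trimethoxy-3-[(triisopropylsilyl)oxy]phenyl}prop-2-en-1-one F2. Acid closes F2, with loss of dimethylamine, to 5,6,7-trimethoxy-8-[(triisopropylsilyl)oxy]-4H-chromen-4-one F3. Enantioselective 1,4-addition of 3,4-dimethoxyphenylboronic acid to F3 should then give 11; the catalyst is Pd(OCOCF3)2 (divalent palladium) with the enantiomer of the tert-butyl pyridine-oxazoline ligand that delivers the 2S product. Conjugate arylation of chromones is a known route to flavanones.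

**Step 2.** Ring formylation may stall because the chelated acetyl group deactivates the arene, and the iminium electrophile may be diverted to aminomethylation at the methyl ketone. The fallback sets out from 2 and returns at 7; it brings in the C8 oxygen through a halide instead of a formyl group. Bromination of 2 with N-bromosuccinimide at the only free ring position should give 1-(3-bromo-2-hydroxy-4,5,6-trimethoxyphenyl)ethan-1-one F4. O-alkylation with 4 (K2CO3, DMF) should give 1-{3-bromo-2-[(3,4-dimethoxybenzyl)oxy]-4,5,6-trimethoxyphenyl}ethan-1-one F5. Miyaura borylation (bis(pinacolato)diboron, Pd(OAc)2, SPhos, KOAc, dioxane) should give 1-{2-[(3,4-dimethoxybenzyl)oxy]-4,5,6-trimethoxy-3-(4,4,5,5-tetramethyl-1,3,2-dioxaborolan-2-yl)phenyl}ethan-1-one F6. Oxidation of the carbon–boron bond with NaBO3 in aqueous THF should give 7.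

**Step 6.** C-acylation of the enolate of a ketone flanked by two ortho substituents may be incomplete, with return of ketone or O-acylation. The aryl silyl ether may also be lost during the aqueous amine stage of the diazo transfer. The fallback sets out from 8 and returns at 10; it builds the diazo group by substitution and elimination instead of diazo transfer. The lithium enolate of 8 is trapped with chlorotrimethylsilane as ({1-{2-[(3,4-dimethoxybenzyl)oxy]-4,5,6-trimethoxy-3-[(triisopropylsilyl)oxy]phenyl}ethenyl}oxy)trimethylsilane F7. N-bromosuccinimide at low temperature should convert F7 into 2-bromo-1-{2-[(3,4-dimethoxybenzyl)oxy]-4,5,6-trimethoxy-3-[(triisopropylsilyl)oxy]phenyl}ethan-1-one F8. N,N'-ditosylhydrazine and DBU should then give 10 by N-alkylation and loss of two sulfinate groups.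

**Step 3.** O-alkylation may be slow because the phenoxide is held by two neighbouring carbonyl groups, while the electron-rich benzylic chloride is consumed by self-alkylation or hydrolysis. The fallback sets out from 3 and returns at 5; it activates the alcohol instead of using a halide. A Mitsunobu reaction of 3 with 3,4-dimethoxybenzyl alcohol (PPh3, diisopropyl azodicarboxylate, THF) should give 5 directly; an acidic phenol is a good Mitsunobu partner and no free phenoxide is involved.

Further compounds

F1 | step 7 | 1-{2-hydroxy-4,5,6-trimethoxy-3-[(triisopropylsilyl)oxy]phenyl}ethan-1-one | CC(=O)c1c(O)c(O[Si](C(C)C)(C(C)C)C(C)C)c(OC)c(OC)c1OC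
F2 | step 7 | (E)-3-(dimethylamino)-1-{2-hydroxy-4,5,6-trimethoxy-3-[(triisopropylsilyl)oxy]phenyl}prop-2-en-1-one | CN(C)/C=C/C(=O)c1c(O)c(O[Si](C(C)C)(C(C)C)C(C)C)c(OC)c(OC)c1OC
F3 | step 7 | 5,6,7-trimethoxy-8-[(triisopropylsilyl)oxy]-4H-chromen-4-one | COc1c(OC)c(OC)c2c(=O)ccoc2c1O[Si](C(C)C)(C(C)C)C(C)C
F4 | step 2 | 1-(3-bromo-2-hydroxy-4,5,6-trimethoxyphenyl)ethan-1-one | CC(=O)c1c(O)c(Br)c(OC)c(OC)c1OC
F5 | step 2 | 1-{3-bromo-2-[(3,4-dimethoxybenzyl)oxy]-4,5,6-trimethoxyphenyl}ethan-1-one | COc1ccc(COc2c(C(C)=O)c(OC)c(OC)c(OC)c2Br)cc1OC
F6 | step 2 | 1-{2-[(3,4-dimethoxybenzyl)oxy]-4,5,6-trimethoxy-3-(4,4,5,5-tetramethyl-1,3,2-dioxaborolan-2-yl)phenyl}ethan-1-one | COc1ccc(COc2c(C(C)=O)c(OC)c(OC)c(OC)c2B3OC(C)(C)C(C)(C)O3)cc1OC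
F7 | step 6 | ({1-{2-[(3,4-dimethoxybenzyl)oxy]-4,5,6-trimethoxy-3-[(triisopropylsilyl)oxy]phenyl}ethenyl}oxy)trimethylsilane | C=C(O[Si](C)(C)C)c1c(OCc2ccc(OC)c(OC)c2)c(O[Si](C(C)C)(C(C)C)C(C)C)c(OC)c(OC)c1OC
F8 | step 6 | 2-bromo-1-{2-[(3,4-dimethoxybenzyl)oxy]-4,5,6-trimethoxy-3-[(triisopropylsilyl)oxy]phenyl}ethan-1-one | BrCC(=O)c1c(OCc2ccc(OC)c(OC)c2)c(O[Si](C(C)C)(C(C)C)C(C)C)c(OC)c(OC)c1OC
F0 | step 3 | none | none
A1 | alternative 1 | 4-[(2S,4S)-4-(tert-butyldimethylsilyloxy)-2-(3,4-dimethoxyphenyl)-3,4-dihydro-2H-pyran-6-yl]-2,3-dimethoxy-4-(trimethylsilyloxy)cyclobut-2-en-1-one | COc1ccc([C@@H]2C[C@H](O[Si](C)(C)C(C)(C)C)C=C(C3(O[Si](C)(C)C)C(OC)=C(OC)C3=O)O2)cc1OC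
A2 | alternative 1 | (2S,4S)-4-(tert-butyldimethylsilyloxy)-2-(3,4-dimethoxyphenyl)-6,7-dimethoxy-8-(trimethylsilyloxy)chroman-5-ol | COc1ccc([C@@H]2C[C@H](O[Si](C)(C)C(C)(C)C)c3c(O)c(OC)c(OC)c(O[Si](C)(C)C)c3O2)cc1OC
A3 | alternative 2 | (2S)-8-(benzyloxy)-2-ethynyl-5,6,7-trimethoxychroman-4-one | C#C[C@@H]1CC(=O)c2c(c(OCc3ccccc3)c(OC)c(OC)c2OC)O1
A4 | alternative 2 | 2,3-dimethoxybuta-1,3-diene | C=C(OC)C(OC)=C
A5 | alternative 2 | (2S)-8-(benzyloxy)-2-(4,5-dimethoxycyclohexa-1,4-dien-1-yl)-5,6,7-trimethoxychroman-4-one | COC1=C(OC)CC([C@@H]2CC(=O)c3c(c(OCc4ccccc4)c(OC)c(OC)c3OC)O2)=CC1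
A6 | alternative 3 | 3-(benzyloxy)-2-hydroxy-4,5,6-trimethoxybenzaldehyde | O=Cc1c(O)c(OCc2ccccc2)c(OC)c(OC)c1OC
A7 | alternative 3 | 3,4-dimethoxystyrene | C=Cc1ccc(OC)c(OC)c1
A8 | alternative 3 | (2S,4S)-8-(benzyloxy)-2-(3,4-dimethoxyphenyl)-4,5,6,7-tetramethoxychromane | COc1ccc([C@@H]2C[C@H](OC)c3c(OC)c(OC)c(OC)c(OCc4ccccc4)c3O2)cc1OC
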